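**Retrosynthetic overview**

1. Isoangustone A ⇐ tetrakis-TBS isoflavone 17 by global desilylation.
2. 17 ⇐ (Z)-3-aryloxy-2-arylacrylic acid 15 by cutting C4–C4a of ring C (intramolecular Friedel–Crafts acylation). The strategy rests on ring A: once C4–C4a is cut, ring A is a 2-prenylphloroglucinol held through O1 at the carbon para to the C6 prenyl group. The two carbons ortho to O1 (future C4a and C8) are then mirror images, and closure at either gives the 5,7-dioxygenated 6-prenyl chromone.
3. 15 ⇐ phenol 5 + (Z)-enol tosylate 13 by cutting O1–C2 (addition–elimination), followed by allyl ester removal.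
4. 5 ⇐ phloroglucinol + prenyl bromide; 13 ⇐ 3-bromo-4,5-dihydroxybenzaldehyde, a prenylstannane and allyl diazoacetate.
5. Ring order: rings A and B come in as aromatic starting materials; ring C is the only ring formed, in step 11.

Key step: step 11

Abbreviations: prenyl = 3-methylbut-2-en-1-yl; TBS = tert-butyldimethylsilyl.

Remark on the chemistry: the C2=C3 geometry of 14 and 15 is assumed to follow from stereoretentive substitution of (Z)-tosylate 13; any (E)-acid that forms should still converge in step 11, because the ionised acid chloride is a vinylogous acylium ion with a rotatable C2–C3 bond.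

**Route**

Step 1
Reactants: 1 phloroglucinol; 2 prenyl bromide
Product: 3 2-prenylphloroglucinol (2-(3-methylbut-2-en-1-yl)benzene-1,3,5-triol)
Conditions: 1 (3 equiv), 2 (1 equiv), DBU (1 equiv), THF, 0 °C to rt
Reagents that add atoms: none
Why: Direct C-allylation of the ambident phloroglucinol anion by an allylic bromide should give the mono-C-prenyl triol, with excess 1 suppressing a second alkylation.

Step 2
Reactants: 3 2-prenylphloroglucinol
Product: 4 1,3,5-tris(TBS-oxy)-2-prenylbenzene
Conditions: TBSCl (3.6 equiv), imidazole (7 equiv), DMF, rt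
Reagents that add atoms: tert-butyldimethylsilyl chloride, CC(C)(C)[Si](C)(C)Cl
Why: Standard imidazole-promoted O-silylation of phenols should cap all three hydroxyls, the two beside the prenyl group included.

Step 3
Reactants: 4 1,3,5-tris(TBS-oxy)-2-prenylbenzene
Product: 5 3,5-bis(TBS-oxy)-4-prenylphenol
Conditions: K2CO3 (0.3 equiv), MeOH/THF 1:2, 0 °C, stopped at partial conversion; recovered 4 recycled
Reagents that add atoms: none
Why: Base-catalysed methanolysis of an aryl silyl ether should occur first at the silicon flanked by two ring hydrogens, since the other two are shielded by the prenyl methylene, and the phenoxide formed slows further cleavage.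

Step 4
Reactants: 6 3-bromo-4,5-dihydroxybenzaldehyde
Product: 7 3-bromo-4,5-bis(TBS-oxy)benzaldehyde
Conditions: TBSCl (2.5 equiv), imidazole (5 equiv), DMF, rt
Reagents that add atoms: tert-butyldimethylsilyl chloride, CC(C)(C)[Si](C)(C)Cl
Why: Imidazole-promoted O-silylation of both catechol hydroxyls; the bromine already marks the future prenyl position ortho to O4.

Step 5
Reactants: 7 3-bromo-4,5-bis(TBS-oxy)benzaldehyde; 8 tributyl(3-methylbut-2-en-1-yl)stannane
Product: 9 3,4-bis(TBS-oxy)-5-prenylbenzaldehyde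
Conditions: Pd(PPh3)4 (5 mol %), degassed toluene, 100 °C
Reagents that add atoms: none
Why: Stille coupling, in which zerovalent palladium inserts into the C–Br bond and the allyl group is delivered from tin; reductive elimination at the less substituted allyl terminus should give the linear prenyl arene, and the neutral, fluoride-free medium spares the silyl ethers and the aldehyde.

Step 6
Reactants: 10 allyl bromoacetate
Product: 11 allyl diazoacetate
Conditions: N,N'-ditosylhydrazine (2 equiv), DBU (5 equiv), THF, 0 °C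
Reagents that add atoms: N,N'-ditosylhydrazine, Cc1ccc(cc1)S(=O)(=O)NNS(=O)(=O)c1ccc(C)cc1
Why: N-alkylation of the sulfonylhydrazide by the bromoacetate followed by two base-induced sulfinate eliminations is a known diazo synthesis and should give the diazo ester without touching the allyl group.

Step 7
Reactants: 9 3,4-bis(TBS-oxy)-5-prenylbenzaldehyde; 11 allyl diazoacetate
Product: 12 allyl (Z)-2-[3,4-bis(TBS-oxy)-5-prenylphenyl]-3-hydroxyprop-2-enoate (the enol form of the 2-aryl-3-oxopropanoate)
Conditions: HBF4·OEt2 (10 mol %), CH2Cl2, −78 °C, slow addition of 11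
Reagents that add atoms: none
Why: Acid-catalysed aldehyde–diazoacetate homologation (the aryl-migration branch of the Roskamp-type reaction): the diazo carbon adds to the protonated aldehyde and the electron-rich aryl group shifts to that carbon as N2 leaves, giving the 2-aryl-3-oxo ester, which rests as the hydrogen-bonded (Z)-enol.

Step 8
Reactants: 12 allyl (Z)-2-aryl-3-hydroxyprop-2-enoate
Product: 13 allyl (Z)-2-[3,4-bis(TBS-oxy)-5-prenylphenyl]-3-(tosyloxy)prop-2-enoate
Conditions: TsCl (1.5 equiv), TMEDA (1.5 equiv), LiCl (1.5 equiv), MeCN, 0 °C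
Reagents that add atoms: p-toluenesulfonyl chloride, Cc1ccc(cc1)S(Cl)(=O)=O
Why: O-sulfonylation of the enolate under lithium chelation between the enolate oxygen and the ester carbonyl should hold these groups cis and give the (Z)-enol tosylate.

Step 9
Reactants: 5 3,5-bis(TBS-oxy)-4-prenylphenol; 13 allyl (Z)-2-aryl-3-(tosyloxy)prop-2-enoate
Product: 14 allyl (Z)-3-[3,5-bis(TBS-oxy)-4-prenylphenoxy]-2-[3,4-bis(TBS-oxy)-5-prenylphenyl]prop-2-enoate
Conditions: Cs2CO3 (1.2 equiv), anhydrous MeCN, 0 °C to rt, 5 and 13 in 1:1 ratio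
Reagents that add atoms: none
Why: Nucleophilic vinylic substitution by addition–elimination: the phenoxide adds to the carbon beta to the ester and the stabilised carbanion expels tosylate faster than it rotates, which should retain the (Z) geometry.

Step 10
Reactants: 14 allyl (Z)-3-aryloxy-2-arylprop-2-enoate
Product: 15 (Z)-3-[3,5-bis(TBS-oxy)-4-prenylphenoxy]-2-[3,4-bis(TBS-oxy)-5-prenylphenyl]prop-2-enoic acid
Conditions: Pd(PPh3)4 (5 mol %), PhSiH3 (2 equiv), CH2Cl2, rt; aqueous work-up
Reagents that add atoms: none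
Why: Allyl ester cleavage through a π-allyl complex of palladium with a hydride scavenger frees the acid under neutral conditions; an amine scavenger is avoided because it would displace the aryloxy group from the vinylogous carbonate.

Step 11
Reactants: 15 (Z)-3-aryloxy-2-arylprop-2-enoic acid
Product: 17 5,7-bis(TBS-oxy)-6-prenyl-3-[3,4-bis(TBS-oxy)-5-prenylphenyl]-4H-chromen-4-one, via acid chloride 16 (not isolated)
Conditions: 1-chloro-N,N,2-trimethylprop-1-en-1-amine (1.2 equiv), CH2Cl2, 0 °C; then Me2AlCl (3 equiv, hexanes), −78 to −20 °C; aq. potassium sodium tartrate (KNaC4H4O6)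
Reagents that add atoms: none
Why: The acid is converted under neutral conditions into acid chloride 16, which Me2AlCl ionises to an acylium ion that is also a ketene-oxocarbenium (ArO+=CH–C(Ar)=C=O); this attacks the ring A carbon ortho to the ether oxygen and para to a silyloxy group, and the ring proton leaves as methane through an Al–CH3 bond, giving the chromone. The closest known reaction type is the Friedel–Crafts cyclisation of 3-aryloxyacrylic acids or their chlorides to chromones, combined with dialkylaluminium chloride-promoted acylation of acid-sensitive electron-rich arenes. Ring C closes as a six-membered ring by electrophilic aromatic substitution, endo with respect to the attacked C4a=C8a arene bond, and no stereocentre is formed. The step needs site selectivity on ring A, and the mirror plane through O1–C8a and C6 of the 2-prenylphloroglucinol ether supplies it, since both ortho carbons lead to the same 6-prenyl product. It also needs the acyl carbon cis to the aryloxy group, which the (Z)-acid provides and which rotation about C2–C3 in the ionised species would restore. Chemoselectivity over the two prenyl alkenes should follow from the high nucleophilicity of the tri-oxygenated ring, the absence of free HCl, and the seven-membered or larger rings that alkene acylation would require.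

Step 12
Reactants: 17 tetrakis-TBS isoflavone
Product: 18 isoangustone A
Conditions: TBAF (5 equiv), AcOH (5 equiv), THF, 0 °C to rt
Reagents that add atoms: none
Why: Fluoride cleavage of the four aryl silyl ethers, buffered with acetic acid so that the catechol and the ortho-prenyl phenols are not exposed to strong base or acid, should release the tetraphenol without chroman formation.

**Compound list**

1 | phloroglucinol | Oc1cc(O)cc(O)c1 | starting material
2 | prenyl bromide (1-bromo-3-methylbut-2-ene) | CC(C)=CCBr | starting material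
3 | 2-prenylphloroglucinol | CC(C)=CCc1c(O)cc(O)cc1O | intermediate
4 | 1,3,5-tris(TBS-oxy)-2-prenylbenzene | CC(C)=CCc1c(O[Si](C)(C)C(C)(C)C)cc(O[Si](C)(C)C(C)(C)C)cc1O[Si](C)(C)C(C)(C)C | intermediate
5 | 3,5-bis(TBS-oxy)-4-prenylphenol | CC(C)=CCc1c(O[Si](C)(C)C(C)(C)C)cc(O)cc1O[Si](C)(C)C(C)(C)C | intermediate
6 | 3-bromo-4,5-dihydroxybenzaldehyde | O=Cc1cc(O)c(O)c(Br)c1 | starting material
7 | 3-bromo-4,5-bis(TBS-oxy)benzaldehyde | O=Cc1cc(O[Si](C)(C)C(C)(C)C)c(O[Si](C)(C)C(C)(C)C)c(Br)c1 | intermediate
8 | tributyl(3-methylbut-2-en-1-yl)stannane | CCCC[Sn](CCCC)(CCCC)CC=C(C)C | starting material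
9 | 3,4-bis(TBS-oxy)-5-prenylbenzaldehyde | O=Cc1cc(CC=C(C)C)c(O[Si](C)(C)C(C)(C)C)c(O[Si](C)(C)C(C)(C)C)c1 | intermediate
10 | allyl bromoacetate | C=CCOC(=O)CBr | starting material
11 | allyl diazoacetate | C=CCOC(=O)C=[N+]=[N-] | intermediate
12 | allyl (Z)-2-[3,4-bis(TBS-oxy)-5-prenylphenyl]-3-hydroxyprop-2-enoate | C=CCOC(=O)/C(=C\O)c1cc(CC=C(C)C)c(O[Si](C)(C)C(C)(C)C)c(O[Si](C)(C)C(C)(C)C)c1 | intermediate
13 | allyl (Z)-2-[3,4-bis(TBS-oxy)-5-prenylphenyl]-3-(tosyloxy)prop-2-enoate | C=CCOC(=O)/C(=C\OS(=O)(=O)c1ccc(C)cc1)c1cc(CC=C(C)C)c(O[Si](C)(C)C(C)(C)C)c(O[Si](C)(C)C(C)(C)C)c1 | intermediate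
14 | allyl (Z)-3-[3,5-bis(TBS-oxy)-4-prenylphenoxy]-2-[3,4-bis(TBS-oxy)-5-prenylphenyl]prop-2-enoate | C=CCOC(=O)/C(=C\Oc1cc(O[Si](C)(C)C(C)(C)C)c(CC=C(C)C)c(O[Si](C)(C)C(C)(C)C)c1)c1cc(CC=C(C)C)c(O[Si](C)(C)C(C)(C)C)c(O[Si](C)(C)C(C)(C)C)c1 | intermediate
15 | (Z)-3-[3,5-bis(TBS-oxy)-4-prenylphenoxy]-2-[3,4-bis(TBS-oxy)-5-prenylphenyl]prop-2-enoic acid | OC(=O)/C(=C\Oc1cc(O[Si](C)(C)C(C)(C)C)c(CC=C(C)C)c(O[Si](C)(C)C(C)(C)C)c1)c1cc(CC=C(C)C)c(O[Si](C)(C)C(C)(C)C)c(O[Si](C)(C)C(C)(C)C)c1 | intermediate
16 | (Z)-3-[3,5-bis(TBS-oxy)-4-prenylphenoxy]-2-[3,4-bis(TBS-oxy)-5-prenylphenyl]prop-2-enoyl chloride | ClC(=O)/C(=C\Oc1cc(O[Si](C)(C)C(C)(C)C)c(CC=C(C)C)c(O[Si](C)(C)C(C)(C)C)c1)c1cc(CC=C(C)C)c(O[Si](C)(C)C(C)(C)C)c(O[Si](C)(C)C(C)(C)C)c1 | intermediate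
17 | 5,7-bis(TBS-oxy)-6-prenyl-3-[3,4-bis(TBS-oxy)-5-prenylphenyl]-4H-chromen-4-one | CC(C)=CCc1c(O[Si](C)(C)C(C)(C)C)cc2occ(-c3cc(CC=C(C)C)c(O[Si](C)(C)C(C)(C)C)c(O[Si](C)(C)C(C)(C)C)c3)c(=O)c2c1O[Si](C)(C)C(C)(C)C | intermediate
18 | isoangustone A | CC(C)=CCc1cc(-c2coc3cc(O)c(CC=C(C)C)c(O)c3c2=O)cc(O)c1O | target

**Step count**

Total: 12 steps. Longest linear sequence: 8 steps (4, 5, 7, 8, 9, 10, 11, 12, from 6).

**Steps most likely to fail**

Step 11. The acylium ion may be captured by a prenyl alkene, a silyl group peri to the new carbonyl may be lost with proton-induced chroman formation, or the enol ether may decompose before closure. The fallback closes the same C4–C4a bond with inverted polarity, sets out from phenol 5 and tosylate 13, and comes back at 17. Phenol 5 would be mono-iodinated at one of its two equivalent ortho carbons (N-iodosuccinimide, CH2Cl2, −40 °C) to give 2-iodo-3,5-bis(TBS-oxy)-4-prenylphenol F1. Substitution on tosylate 13 under the conditions of step 9 would give allyl (Z)-3-[2-iodo-3,5-bis(TBS-oxy)-4-prenylphenoxy]-2-[3,4-bis(TBS-oxy)-5-prenylphenyl]prop-2-enoate F2. Iodine–lithium exchange (n-BuLi, THF, −100 °C) and Parham cyclisation of the aryllithium onto the allyl ester would then give chromone 17, which continues to step 12.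

Step 7. The acid catalyst may protonate the prenyl alkene or strip a silyl group, and hydride shift may compete with aryl shift to give the beta-keto ester. The fallback sets out from aldehyde 9 and comes back at 12 by base-mediated formylation of an arylacetate. Pinnick oxidation (NaClO2, NaH2PO4, 2-methylbut-2-ene, t-BuOH/H2O) would give 3,4-bis(TBS-oxy)-5-prenylbenzoic acid F3. Conversion to the acid chloride with 1-chloro-N,N,2-trimethylprop-1-en-1-amine and treatment with Me3SiCHN2 would give 2-diazo-1-[3,4-bis(TBS-oxy)-5-prenylphenyl]ethan-1-one F4. Wolff rearrangement of this Arndt–Eistert intermediate (silver benzoate AgO2CPh, Et3N, allyl alcohol/THF) would give allyl 2-[3,4-bis(TBS-oxy)-5-prenylphenyl]acetate F5. Claisen formylation (LiN(SiMe3)2, allyl formate, THF, −78 °C) would then deliver 12.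

Step 3. Cleavage may be poorly site-selective among the three silyl ethers or may run on to the diol. The fallback reverses the sense of differentiation by blocking the exposed oxygen first; it sets out from triol 3 and comes back at 5. Acylation with pivaloyl chloride (1 equiv, pyridine, CH2Cl2, −40 °C) at the hydroxyl flanked by two ring hydrogens would give 3,5-dihydroxy-4-prenylphenyl pivalate F6. Silylation (TBSCl, imidazole, DMF) would give 3,5-bis(TBS-oxy)-4-prenylphenyl pivalate F7. Reductive removal of the pivalate (i-Bu2AlH, CH2Cl2, −78 °C) would give phenol 5.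

**Further compounds**

F1 | step 11 | 2-iodo-3,5-bis(TBS-oxy)-4-prenylphenol | CC(C)=CCc1c(O[Si](C)(C)C(C)(C)C)cc(O)c(I)c1O[Si](C)(C)C(C)(C)C
F2 | step 11 | allyl (Z)-3-[2-iodo-3,5-bis(TBS-oxy)-4-prenylphenoxy]-2-[3,4-bis(TBS-oxy)-5-prenylphenyl]prop-2-enoate | C=CCOC(=O)/C(=C\Oc1cc(O[Si](C)(C)C(C)(C)C)c(CC=C(C)C)c(O[Si](C)(C)C(C)(C)C)c1I)c1cc(CC=C(C)C)c(O[Si](C)(C)C(C)(C)C)c(O[Si](C)(C)C(C)(C)C)c1
F3 | step 7 | 3,4-bis(TBS-oxy)-5-prenylbenzoic acid | OC(=O)c1cc(CC=C(C)C)c(O[Si](C)(C)C(C)(C)C)c(O[Si](C)(C)C(C)(C)C)c1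
F4 | step 7 | 2-diazo-1-[3,4-bis(TBS-oxy)-5-prenylphenyl]ethan-1-one | [N-]=[N+]=CC(=O)c1cc(CC=C(C)C)c(O[Si](C)(C)C(C)(C)C)c(O[Si](C)(C)C(C)(C)C)c1
F5 | step 7 | allyl 2-[3,4-bis(TBS-oxy)-5-prenylphenyl]acetate | C=CCOC(=O)Cc1cc(CC=C(C)C)c(O[Si](C)(C)C(C)(C)C)c(O[Si](C)(C)C(C)(C)C)c1
F6 | step 3 | 3,5-dihydroxy-4-prenylphenyl pivalate | CC(C)=CCc1c(O)cc(OC(=O)C(C)(C)C)cc1O
F7 | step 3 | 3,5-bis(TBS-oxy)-4-prenylphenyl pivalate | CC(C)=CCc1c(O[Si](C)(C)C(C)(C)C)cc(OC(=O)C(C)(C)C)cc1O[Si](C)(C)C(C)(C)C
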